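**Retrosynthetic overview**
1. Target 20 ⇐ bis-MOM flavanone 19 ⇐ 2'-hydroxychalcone 18: the O1–C2 bond is cut, so ring C is closed last by a catalytic enantioselective 6-endo oxa-Michael addition that sets C2.
2. 18 ⇐ Claisen–Schmidt condensation of lavandulyl acetophenone 14 (ring A) with aldehyde 16 (ring B).
3. 14 ⇐ Negishi sp3–sp2 coupling of aryl iodide 12 with (S)-lavandulyl iodide 9.
4. 9 ⇐ Evans deconjugative α-prenylation of an N-senecioyl oxazolidinone, which sets the side-chain stereocentre.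
5. Rings A and B are bought as arenes; only ring C is built.

Assumption: 10 and 15 are taken as catalogue compounds, and catalyst A of step 10 is made separately from D- or L-tert-leucine and not counted as a route step; the first test cyclisation shows the facial sense and settles the choice.

Catalyst A: 1-[3,5-bis(trifluoromethyl)phenyl]-3-(3,3-dimethyl-1-{[tris(4-methoxyphenyl)phosphanylidene]amino}butan-2-yl)thiourea (stereochemistry not shown), CC(C)(C)C(CN=P(c1ccc(OC)cc1)(c1ccc(OC)cc1)c1ccc(OC)cc1)NC(=S)Nc1cc(C(F)(F)F)cc(C(F)(F)F)c1.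

Note on descriptors: the side-chain centre is (S) in 7, 8, 9 and 13 and (R) from 14 onward. Only the CIP ranking changes (C=O, CH2OH, CH2I and CH2Zn outrank isopropenyl; CH2Ar does not); the spatial arrangement is never altered.

**Route**

Step 1
Reactants: 1 (4S)-4-benzyl-1,3-oxazolidin-2-one; 2 3-methylbut-2-enoyl chloride
Product: 4 (4S)-4-benzyl-3-(3-methylbut-2-enoyl)-1,3-oxazolidin-2-one, via lithium oxazolidinide 3 (not isolated)
Conditions: n-BuLi, THF, −78 °C; then 2, −78 → 0 °C
Reagents that add atoms: n-butyllithium, [Li]CCCC (supplies only the lithium of intermediate 3; no atoms in 4)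
Why: N-acylation of the lithiated Evans auxiliary at low temperature is fast and avoids the vinylketene/deconjugation pathway that amine bases open with this acid chloride; no stereocentre is formed.

Step 2
Reactants: 4 (4S)-4-benzyl-3-(3-methylbut-2-enoyl)-1,3-oxazolidin-2-one; 5 1-bromo-3-methylbut-2-ene (prenyl bromide)
Product: 7 (4S)-4-benzyl-3-[(2S)-5-methyl-2-(prop-1-en-2-yl)hex-4-enoyl]-1,3-oxazolidin-2-one, via sodium dienolate 6 (not isolated)
Conditions: NaN(SiMe3)2, THF, −78 °C; then 5, −78 → −40 °C; NH4Cl quench at −78 °C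
Reagents that add atoms: sodium bis(trimethylsilyl)amide, C[Si](C)(C)N([Na])[Si](C)(C)C (supplies only the sodium of intermediate 6; no atoms in 7)
Why: Evans deconjugative α-alkylation: γ-deprotonation gives the chelated (Z)-dienolate 6, which the allylic bromide alkylates at the α-carbon on the face opposite the benzyl group, setting the (2S) side-chain centre with high diastereoselectivity and moving the alkene into the isopropenyl position.

Step 3
Reactants: 7 (4S)-4-benzyl-3-[(2S)-5-methyl-2-(prop-1-en-2-yl)hex-4-enoyl]-1,3-oxazolidin-2-one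
Product: 8 (2S)-5-methyl-2-(prop-1-en-2-yl)hex-4-en-1-ol
Conditions: LiBH4, MeOH (1 equiv), Et2O, 0 °C
Reagents that add atoms: none
Why: Reductive cleavage of the N-acyl oxazolidinone by LiBH4 attacks the exocyclic carbonyl and gives the primary alcohol without epimerising the α-centre, with the auxiliary recovered.

Step 4
Reactants: 8 (2S)-5-methyl-2-(prop-1-en-2-yl)hex-4-en-1-ol
Product: 9 (3S)-3-(iodomethyl)-2,6-dimethylhepta-1,5-diene
Conditions: PPh3, I2, imidazole, CH2Cl2, 0 °C → rt
Reagents that add atoms: iodine, II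
Why: Appel-type iodination displaces the activated primary oxygen by SN2 at CH2, so the neighbouring stereocentre is untouched.

Step 5
Reactants: 10 1-(2,4-dihydroxy-6-methoxyphenyl)ethan-1-one
Product: 11 1-[2-hydroxy-6-methoxy-4-(methoxymethoxy)phenyl]ethan-1-one
Conditions: MOMCl (1.05 equiv), K2CO3, acetone, 0 °C → rt
Reagents that add atoms: chloromethyl methyl ether, COCCl
Why: Williamson-type O-alkylation is selective for the more acidic, unhindered 4-OH because the 2-OH is locked in a hydrogen bond to the ketone.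

Step 6
Reactants: 11 1-[2-hydroxy-6-methoxy-4-(methoxymethoxy)phenyl]ethan-1-one
Product: 12 1-[2-hydroxy-3-iodo-6-methoxy-4-(methoxymethoxy)phenyl]ethan-1-one
Conditions: NIS (1.05 equiv), MeCN, 0 °C, dark
Reagents that add atoms: N-iodosuccinimide, O=C1CCC(=O)N1I
Why: Electrophilic aromatic iodination of the phloroglucinol-type ring goes ortho to the free phenol (C3), as it does with the 4,6-dimethyl ether analogue, and neutral NIS leaves the MOM acetal intact.

Step 7
Reactants: 9 (3S)-3-(iodomethyl)-2,6-dimethylhepta-1,5-diene; 12 1-[2-hydroxy-3-iodo-6-methoxy-4-(methoxymethoxy)phenyl]ethan-1-one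
Product: 14 1-{2-hydroxy-6-methoxy-4-(methoxymethoxy)-3-[(2R)-5-methyl-2-(prop-1-en-2-yl)hex-4-en-1-yl]phenyl}ethan-1-one, via lavandulylzinc iodide 13 (not isolated)
Conditions: 9, Zn dust, LiCl, THF, 40 °C; then slow addition (1.6 equiv) to 12, Pd(OAc)2 (3 mol %), CPhos (6 mol %), THF, 25 → 45 °C
Reagents that add atoms: zinc, [Zn] (only in intermediate 13; no atoms in 14)
Why: Negishi sp3–sp2 cross-coupling: LiCl-assisted zinc insertion gives primary alkylzinc 13 without touching its β-stereocentre, the CPhos-ligated palladium catalyst couples the hindered aryl iodide faster than β-hydride elimination, and the chelated 2-OH protonates the zinc reagent only slowly (hence the excess).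

Step 8
Reactants: 15 4-hydroxy-2-methoxybenzaldehyde
Product: 16 2-methoxy-4-(methoxymethoxy)benzaldehyde
Conditions: MOMCl, K2CO3, acetone, rt
Reagents that add atoms: chloromethyl methyl ether, COCCl
Why: Williamson-type MOM protection caps the only phenol, which as a phenoxide would deactivate the aldehyde in the aldol step and the enone in the cyclisation.

Step 9
Reactants: 14 1-{2-hydroxy-6-methoxy-4-(methoxymethoxy)-3-[(2R)-5-methyl-2-(prop-1-en-2-yl)hex-4-en-1-yl]phenyl}ethan-1-one; 16 2-methoxy-4-(methoxymethoxy)benzaldehyde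
Product: 18 (2E)-1-{2-hydroxy-6-methoxy-4-(methoxymethoxy)-3-[(2R)-5-methyl-2-(prop-1-en-2-yl)hex-4-en-1-yl]phenyl}-3-[2-methoxy-4-(methoxymethoxy)phenyl]prop-2-en-1-one, via aldol adduct 17 (not isolated)
Conditions: KOH, EtOH/H2O, 0 °C → rt; cold aq. AcOH quench
Reagents that add atoms: none
Why: Claisen–Schmidt condensation: the methyl ketone enolate adds to the non-enolisable aldehyde and aldol 17 dehydrates by E1cB to the (E)-enone, which rests as the open 2'-phenoxide in strong base so that no racemic flavanone is carried forward.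

Step 10
Reactants: 18 (2E)-1-{2-hydroxy-6-methoxy-4-(methoxymethoxy)-3-[(2R)-5-methyl-2-(prop-1-en-2-yl)hex-4-en-1-yl]phenyl}-3-[2-methoxy-4-(methoxymethoxy)phenyl]prop-2-en-1-one
Product: 19 (2S)-5-methoxy-7-(methoxymethoxy)-2-[2-methoxy-4-(methoxymethoxy)phenyl]-8-[(2R)-5-methyl-2-(prop-1-en-2-yl)hex-4-en-1-yl]-2,3-dihydro-4H-chromen-4-one
Conditions: catalyst A (10 mol %, the enantiomer that gives the (2S) flavanone), toluene (0.05 M), −20 °C, 24–48 h; AcOH quench at −20 °C
Reagents that add atoms: none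
Why: Proposed new method: a bifunctional iminophosphorane–thiourea superbase, several pKa units more basic than a cinchona quinuclidine, deprotonates the hydrogen-bonded 2'-OH to a tight chiral aminophosphonium phenoxide ion pair while its thiourea binds the carbonyl of the enone (twisted out of conjugation with ring A by the 6'-OMe group and therefore still electrophilic), so the phenoxide closes the ring by 6-endo-trig attack on the Si face of C-β to set (2S) and the P–N–H protonates the enolate, the cold acidic quench stopping retro-oxa-Michael erosion; the closest known reaction types are the iminophosphorane-catalysed intramolecular oxa-Michael addition of alcohols to unsaturated esters and amides and the thiourea-catalysed cyclisation of ester-activated 2'-hydroxychalcones, neither shown on an unactivated, doubly ortho-substituted chalcone.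

Step 11
Reactants: 19 (2S)-5-methoxy-7-(methoxymethoxy)-2-[2-methoxy-4-(methoxymethoxy)phenyl]-8-[(2R)-5-methyl-2-(prop-1-en-2-yl)hex-4-en-1-yl]-2,3-dihydro-4H-chromen-4-one
Product: 20 (2S)-7-hydroxy-2-(4-hydroxy-2-methoxyphenyl)-5-methoxy-8-[(2R)-5-methyl-2-(prop-1-en-2-yl)hex-4-en-1-yl]-2,3-dihydro-4H-chromen-4-one
Conditions: HCl (1.25 M in MeOH), MeOH/THF, 0 °C → rt
Reagents that add atoms: none
Why: Acid-catalysed acetal exchange to methanol removes both MOM groups under the mild conditions used to unmask prenylated 2'-hydroxy-6'-methoxy chalcones and flavanones, which leave trisubstituted and 1,1-disubstituted alkenes alone and do not open the pyranone ring, so both stereocentres are retained.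

**Compound list**
1 | (4S)-4-benzyl-1,3-oxazolidin-2-one | O=C1N[C@@H](Cc2ccccc2)CO1 | starting material
2 | 3-methylbut-2-enoyl chloride | CC(C)=CC(Cl)=O | starting material
3 | lithium (4S)-4-benzyl-2-oxo-1,3-oxazolidin-3-ide (not isolated) | [Li+].O=C1[N-][C@@H](Cc2ccccc2)CO1 | intermediate
4 | (4S)-4-benzyl-3-(3-methylbut-2-enoyl)-1,3-oxazolidin-2-one | CC(C)=CC(=O)N1[C@@H](Cc2ccccc2)COC1=O | intermediate
5 | 1-bromo-3-methylbut-2-ene (prenyl bromide) | CC(C)=CCBr | starting material
6 | sodium (Z)-dienolate of 4 (not isolated) | [Na+].C=C(C)/C=C(\[O-])N1[C@@H](Cc2ccccc2)COC1=O | intermediate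
7 | (4S)-4-benzyl-3-[(2S)-5-methyl-2-(prop-1-en-2-yl)hex-4-enoyl]-1,3-oxazolidin-2-one | C=C(C)[C@H](CC=C(C)C)C(=O)N1[C@@H](Cc2ccccc2)COC1=O | intermediate
8 | (2S)-5-methyl-2-(prop-1-en-2-yl)hex-4-en-1-ol ((S)-lavandulol) | C=C(C)[C@H](CC=C(C)C)CO | intermediate
9 | (3S)-3-(iodomethyl)-2,6-dimethylhepta-1,5-diene | C=C(C)[C@H](CC=C(C)C)CI | intermediate
10 | 1-(2,4-dihydroxy-6-methoxyphenyl)ethan-1-one | CC(=O)c1c(O)cc(O)cc1OC | starting material
11 | 1-[2-hydroxy-6-methoxy-4-(methoxymethoxy)phenyl]ethan-1-one | CC(=O)c1c(O)cc(OCOC)cc1OC | intermediate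
12 | 1-[2-hydroxy-3-iodo-6-methoxy-4-(methoxymethoxy)phenyl]ethan-1-one | CC(=O)c1c(O)c(I)c(OCOC)cc1OC | intermediate
13 | [(2S)-5-methyl-2-(prop-1-en-2-yl)hex-4-en-1-yl]zinc iodide (not isolated) | C=C(C)[C@H](CC=C(C)C)C[Zn]I | intermediate
14 | 1-{2-hydroxy-6-methoxy-4-(methoxymethoxy)-3-[(2R)-5-methyl-2-(prop-1-en-2-yl)hex-4-en-1-yl]phenyl}ethan-1-one | C=C(C)[C@H](CC=C(C)C)Cc1c(O)c(C(C)=O)c(OC)cc1OCOC | intermediate
15 | 4-hydroxy-2-methoxybenzaldehyde | COc1cc(O)ccc1C=O | starting material
16 | 2-methoxy-4-(methoxymethoxy)benzaldehyde | COCOc1ccc(C=O)c(OC)c1 | intermediate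
17 | 3-hydroxy-1-{2-hydroxy-6-methoxy-4-(methoxymethoxy)-3-[(2R)-5-methyl-2-(prop-1-en-2-yl)hex-4-en-1-yl]phenyl}-3-[2-methoxy-4-(methoxymethoxy)phenyl]propan-1-one (both carbinol epimers; not isolated) | C=C(C)[C@H](CC=C(C)C)Cc1c(O)c(C(=O)CC(O)c2ccc(OCOC)cc2OC)c(OC)cc1OCOC | intermediate
18 | (2E)-1-{2-hydroxy-6-methoxy-4-(methoxymethoxy)-3-[(2R)-5-methyl-2-(prop-1-en-2-yl)hex-4-en-1-yl]phenyl}-3-[2-methoxy-4-(methoxymethoxy)phenyl]prop-2-en-1-one | C=C(C)[C@H](CC=C(C)C)Cc1c(O)c(C(=O)/C=C/c2ccc(OCOC)cc2OC)c(OC)cc1OCOC | intermediate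
19 | (2S)-5-methoxy-7-(methoxymethoxy)-2-[2-methoxy-4-(methoxymethoxy)phenyl]-8-[(2R)-5-methyl-2-(prop-1-en-2-yl)hex-4-en-1-yl]-2,3-dihydro-4H-chromen-4-one | C=C(C)[C@H](CC=C(C)C)Cc1c(OCOC)cc(OC)c2c1O[C@H](c1ccc(OCOC)cc1OC)CC2=O | intermediate
20 | (2S)-7-hydroxy-2-(4-hydroxy-2-methoxyphenyl)-5-methoxy-8-[(2R)-5-methyl-2-(prop-1-en-2-yl)hex-4-en-1-yl]-2,3-dihydro-4H-chromen-4-one ((2S)-2'-methoxykurarinone) | C=C(C)[C@H](CC=C(C)C)Cc1c(O)cc(OC)c2c1O[C@H](c1ccc(O)cc1OC)CC2=O | target

**Step count and risks**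

Total steps: 11. Longest linear sequence: 8 (steps 1, 2, 3, 4, 7, 9, 10, 11).

Stereocentres: the side-chain centre is set in step 2 and never becomes enolisable or part of a reacting centre afterwards. C2 is set in step 10 and sees only the mild acid of step 11.

Most likely to fail, first: step 7, the Negishi coupling. The aryl iodide is flanked by two oxygen substituents and carries a free phenol, and the β-branched alkylzinc can be lost to protonolysis or β-hydride elimination. The fallback reverses the polarity and uses no palladium. It sets out from iodide 9 and commercial 5-methoxyresorcinol (COc1cc(O)cc(O)c1). The diphenol is converted with NaH and MOMCl in DMF into 1-methoxy-3,5-bis(methoxymethoxy)benzene F1. n-BuLi in THF at 0 °C removes the proton between the two MOM ethers to give [4-methoxy-2,6-bis(methoxymethoxy)phenyl]lithium F2. This is alkylated by 9 (CuBr·SMe2 10 mol %, THF/DMPU, −20 °C → rt) to 5-methoxy-1,3-bis(methoxymethoxy)-2-[(2R)-5-methyl-2-(prop-1-en-2-yl)hex-4-en-1-yl]benzene F3. A second lithiation with n-BuLi, at one of the two equivalent remaining ring positions, gives {6-methoxy-2,4-bis(methoxymethoxy)-3-[(2R)-5-methyl-2-(prop-1-en-2-yl)hex-4-en-1-yl]phenyl}lithium F4. N-methoxy-N-methylacetamide converts it into 1-{6-methoxy-2,4-bis(methoxymethoxy)-3-[(2R)-5-methyl-2-(prop-1-en-2-yl)hex-4-en-1-yl]phenyl}ethan-1-one F5. Carbonyl-assisted cleavage of the MOM ether ortho to the acetyl group (cat. HCl, MeOH, 0 °C, stopped at mono-cleavage) brings the sequence back to the route at 14. The symmetry of F1 and F3 also removes any question of regiochemistry in the iodination.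

Second: step 10, the proposed catalytic asymmetric oxa-Michael cyclisation. The hindered chalcone may cyclise slowly, and retro-oxa-Michael ring opening under the strong base could erode selectivity at C2. The fallback uses only known chemistry and sets out from chalcone 18. Thermodynamic cyclisation with NaOAc in refluxing EtOH gives 19 together with its C2 epimer, (2R)-5-methoxy-7-(methoxymethoxy)-2-[2-methoxy-4-(methoxymethoxy)phenyl]-8-[(2R)-5-methyl-2-(prop-1-en-2-yl)hex-4-en-1-yl]-2,3-dihydro-4H-chromen-4-one F6. Because the side chain is enantiopure the two are diastereomers, and they are separated by preparative HPLC on a cellulose tris(3,5-dimethylphenylcarbamate) phase. F6 is re-equilibrated through 18 under the same NaOAc conditions and recycled. The sequence comes back to the route at 19.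

Third: step 11, the global MOM removal. With ring C closed, acid can add the 7-OH across the isopropenyl alkene (chroman formation) or epimerise C2 through ring opening. The fallback changes the protecting-group strategy and sets out from chalcone 18. The MOM groups are removed at the chalcone stage (HCl, MeOH, rt), where there is no C2 centre to lose and where the prenyl analogue is known to survive, giving (2E)-1-{2,4-dihydroxy-6-methoxy-3-[(2R)-5-methyl-2-(prop-1-en-2-yl)hex-4-en-1-yl]phenyl}-3-(4-hydroxy-2-methoxyphenyl)prop-2-en-1-one F7. TBSCl and imidazole in DMF at 0 °C silylate the two unhindered phenols but not the chelated 2'-OH, giving (2E)-1-{4-[(tert-butyldimethylsilyl)oxy]-2-hydroxy-6-methoxy-3-[(2R)-5-methyl-2-(prop-1-en-2-yl)hex-4-en-1-yl]phenyl}-3-{4-[(tert-butyldimethylsilyl)oxy]-2-methoxyphenyl}prop-2-en-1-one F8. Cyclisation under the step 10 protocol (or its fallback) gives (2S)-7-[(tert-butyldimethylsilyl)oxy]-2-{4-[(tert-butyldimethylsilyl)oxy]-2-methoxyphenyl}-5-methoxy-8-[(2R)-5-methyl-2-(prop-1-en-2-yl)hex-4-en-1-yl]-2,3-dihydro-4H-chromen-4-one F9. Buffered fluoride (HF·pyridine, THF/pyridine, 0 °C) then frees both phenols under non-acidic, non-basic conditions, and the sequence comes back to the route at 20.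

**Further compounds**
F1 | step 7 | 1-methoxy-3,5-bis(methoxymethoxy)benzene | COCOc1cc(OC)cc(OCOC)c1
F2 | step 7 | [4-methoxy-2,6-bis(methoxymethoxy)phenyl]lithium | [Li]c1c(OCOC)cc(OC)cc1OCOC
F3 | step 7 | 5-methoxy-1,3-bis(methoxymethoxy)-2-[(2R)-5-methyl-2-(prop-1-en-2-yl)hex-4-en-1-yl]benzene | C=C(C)[C@H](CC=C(C)C)Cc1c(OCOC)cc(OC)cc1OCOC
F4 | step 7 | {6-methoxy-2,4-bis(methoxymethoxy)-3-[(2R)-5-methyl-2-(prop-1-en-2-yl)hex-4-en-1-yl]phenyl}lithium | C=C(C)[C@H](CC=C(C)C)Cc1c(OCOC)cc(OC)c([Li])c1OCOC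
F5 | step 7 | 1-{6-methoxy-2,4-bis(methoxymethoxy)-3-[(2R)-5-methyl-2-(prop-1-en-2-yl)hex-4-en-1-yl]phenyl}ethan-1-one | C=C(C)[C@H](CC=C(C)C)Cc1c(OCOC)cc(OC)c(C(C)=O)c1OCOC
F6 | step 10 | (2R)-5-methoxy-7-(methoxymethoxy)-2-[2-methoxy-4-(methoxymethoxy)phenyl]-8-[(2R)-5-methyl-2-(prop-1-en-2-yl)hex-4-en-1-yl]-2,3-dihydro-4H-chromen-4-one | C=C(C)[C@H](CC=C(C)C)Cc1c(OCOC)cc(OC)c2c1O[C@@H](c1ccc(OCOC)cc1OC)CC2=O
F7 | step 11 | (2E)-1-{2,4-dihydroxy-6-methoxy-3-[(2R)-5-methyl-2-(prop-1-en-2-yl)hex-4-en-1-yl]phenyl}-3-(4-hydroxy-2-methoxyphenyl)prop-2-en-1-one | C=C(C)[C@H](CC=C(C)C)Cc1c(O)c(C(=O)/C=C/c2ccc(O)cc2OC)c(OC)cc1O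
F8 | step 11 | (2E)-1-{4-[(tert-butyldimethylsilyl)oxy]-2-hydroxy-6-methoxy-3-[(2R)-5-methyl-2-(prop-1-en-2-yl)hex-4-en-1-yl]phenyl}-3-{4-[(tert-butyldimethylsilyl)oxy]-2-methoxyphenyl}prop-2-en-1-one | C=C(C)[C@H](CC=C(C)C)Cc1c(O)c(C(=O)/C=C/c2ccc(O[Si](C)(C)C(C)(C)C)cc2OC)c(OC)cc1O[Si](C)(C)C(C)(C)C
F9 | step 11 | (2S)-7-[(tert-butyldimethylsilyl)oxy]-2-{4-[(tert-butyldimethylsilyl)oxy]-2-methoxyphenyl}-5-methoxy-8-[(2R)-5-methyl-2-(prop-1-en-2-yl)hex-4-en-1-yl]-2,3-dihydro-4H-chromen-4-one | C=C(C)[C@H](CC=C(C)C)Cc1c(O[Si](C)(C)C(C)(C)C)cc(OC)c2c1O[C@H](c1ccc(O[Si](C)(C)C(C)(C)C)cc1OC)CC2=O
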